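**Retrosynthetic overview**
- Lignan numbering is used: syringyl side C7–C8–C9, guaiacyl side C7'–C8'–C9'; ring A = O–C7'–C8'–C8–C9, ring B = O–C7–C8–C8'–C9'; the target is (7R,8S,7'S,8'R).
- The strategy rests on one feature: the tertiary C8–OH and the ring A oxygen on C9 form a 1,2-diol, which can carry the guaiacyl carbon C7' as a spiro-dioxolane directly beside the enolisable C8' of a ring B γ-lactone (C9'=O).
- Last disconnections: the two phenol protecting groups, then the ring B CH2 (C9') back to the lactone carbonyl via the lactol.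
- Key disconnection C8'–C7' (ring A): the spiro acetal is opened to an O9=C7' oxocarbenium ion that the lactone silyl ketene acetal captures, so the dioxolane trades its C8 oxygen for C8'.
- Ring B lactone diol: the C7–O bond comes from invertive opening of a Sharpless epoxide (sets C8, then C7) by a tert-butyl ester; the chain comes from syringaldehyde by Horner–Wadsworth–Emmons olefination. Ring order: B, then A.

Key step: step 10

Remark: the acetal is carried as a mixture of C7' epimers, since that centre becomes planar in the key step. The syringyl phenol is carried as a tosylate so that two i-Bu2AlH reductions and three Lewis acid steps leave it and the C7–O bond alone.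

**Step 1**
Reactants: 1 syringaldehyde (4-hydroxy-3,5-dimethoxybenzaldehyde)
Product: 2 4-formyl-2,6-dimethoxyphenyl 4-methylbenzenesulfonate
Conditions: TsCl, Et3N, 4-(dimethylamino)pyridine (cat.), CH2Cl2, 0 °C to rt
Reagents that add atoms: p-toluenesulfonyl chloride, Cc1ccc(cc1)S(=O)(=O)Cl
Why: Phenol O-sulfonylation; the electron-withdrawing, hydride-stable tosylate should keep the C7 benzylic position from ionising in steps 6, 10 and 12.

**Step 2**
Reactants: 3 triethyl phosphonoacetate; 4 tert-butyl bromoacetate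
Product: 5 4-tert-butyl 1-ethyl 2-(diethoxyphosphoryl)butanedioate
Conditions: NaH, THF, 0 °C to rt
Reagents that add atoms: none
Why: SN2 C-alkylation of the sodium phosphonoacetate anion gives the phosphonosuccinate that supplies C8, C9, C8' and C9'.

**Step 3**
Reactants: 2 4-formyl-2,6-dimethoxyphenyl 4-methylbenzenesulfonate; 5 4-tert-butyl 1-ethyl 2-(diethoxyphosphoryl)butanedioate
Product: 6 4-tert-butyl 1-ethyl (2E)-2-{[3,5-dimethoxy-4-(tosyloxy)phenyl]methylidene}butanedioate
Conditions: NaH, THF, 0 °C to rt; minor (Z)-isomer removed by chromatography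
Reagents that add atoms: none
Why: Horner–Wadsworth–Emmons olefination of a stabilised phosphonate should give mainly the (E)-alkene (aryl trans to CO2Et, cis to CH2CO2t-Bu), the geometry that the anti oxygenation of steps 5 and 6 requires.

**Step 4**
Reactants: 6 4-tert-butyl 1-ethyl (2E)-2-{[3,5-dimethoxy-4-(tosyloxy)phenyl]methylidene}butanedioate
Product: 8 tert-butyl (3E)-4-[3,5-dimethoxy-4-(tosyloxy)phenyl]-3-(hydroxymethyl)but-3-enoate, via enal 7 (not isolated)
Conditions: i-Bu2AlH (2.2 equiv), CH2Cl2, −78 °C; aq. potassium sodium tartrate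
Reagents that add atoms: none
Why: i-Bu2AlH reduction of the conjugated ethyl ester through the enal to the allylic alcohol at −78 °C, where the hindered tert-butyl ester and the aryl sulfonate should not react.

**Step 5**
Reactants: 8 tert-butyl (3E)-4-[3,5-dimethoxy-4-(tosyloxy)phenyl]-3-(hydroxymethyl)but-3-enoate
Product: 9 tert-butyl 2-{(2S,3S)-3-[3,5-dimethoxy-4-(tosyloxy)phenyl]-2-(hydroxymethyl)oxiran-2-yl}acetate
Conditions: Ti(Oi-Pr)4 (10 mol %), L-(+)-diethyl tartrate (12 mol %), t-BuOOH, 4 Å molecular sieves, CH2Cl2, −20 °C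
Reagents that add atoms: tert-butyl hydroperoxide, CC(C)(C)OO
Why: Sharpless asymmetric epoxidation of a 2-substituted (E)-cinnamyl-type alcohol; L-(+)-tartrate should deliver oxygen to the face that gives the (2S,3S)-epoxide, which fixes C8 as S and places the epoxide oxygen syn on C7.

**Step 6**
Reactants: 9 tert-butyl 2-{(2S,3S)-3-[3,5-dimethoxy-4-(tosyloxy)phenyl]-2-(hydroxymethyl)oxiran-2-yl}acetate
Product: 10 (4S,5R)-5-[3,5-dimethoxy-4-(tosyloxy)phenyl]-4-hydroxy-4-(hydroxymethyl)oxolan-2-one (aryl cis to the 4-OH; lignan 7R,8S)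
Conditions: BF3·OEt2 (1.1 equiv), CH2Cl2, −78 to −20 °C
Reagents that add atoms: none
Why: BF3-promoted intramolecular epoxide opening at the benzylic carbon by the tert-butyl ester carbonyl with loss of 2-methylpropene, a known mode for epoxy tert-butyl esters and carbonates; backside attack inverts C7 to R so that the aryl group ends cis to the C8 hydroxyl, and because the lactone C–O bond is made at C7 the lactone cannot form on the C9 oxygen.

**Step 7**
Reactants: 11 vanillin
Product: 12 4-[(tert-butyldimethylsilyl)oxy]-3-methoxybenzaldehyde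
Conditions: t-BuMe2SiCl, imidazole, DMF, rt
Reagents that add atoms: tert-butyldimethylsilyl chloride, CC(C)(C)[Si](C)(C)Cl
Why: Silylation of the phenol; the silyl ether keeps the guaiacyl ring donating enough to stabilise the C7' oxocarbenium ion of step 10.

**Step 8**
Reactants: 12 4-[(tert-butyldimethylsilyl)oxy]-3-methoxybenzaldehyde
Product: 13 tert-butyl[4-(dimethoxymethyl)-2-methoxyphenoxy]dimethylsilane
Conditions: HC(OMe)3, pyridinium p-toluenesulfonate (cat.), MeOH, rt
Reagents that add atoms: trimethyl orthoformate, COC(OC)OC; methanol, CO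
Why: Acid-catalysed acetalisation with the orthoformate as water scavenger gives an acetal that exchanges under mild conditions in step 9.

**Step 9**
Reactants: 10 (4S,5R)-5-[3,5-dimethoxy-4-(tosyloxy)phenyl]-4-hydroxy-4-(hydroxymethyl)oxolan-2-one; 13 tert-butyl[4-(dimethoxymethyl)-2-methoxyphenoxy]dimethylsilane
Product: 14 (5S,6R)-2-{4-[(tert-butyldimethylsilyl)oxy]-3-methoxyphenyl}-6-[3,5-dimethoxy-4-(tosyloxy)phenyl]-1,3,7-trioxaspiro[4.4]nonan-8-one (ring B lactone with the C8/C9 diol as spiro-dioxolane of C7'; both C2 epimers)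
Conditions: pyridinium p-toluenesulfonate (cat.), toluene, 50 °C, reduced pressure (removal of MeOH)
Reagents that add atoms: none
Why: Transacetalisation of the 1,2-diol (tertiary C8–OH, primary C9–OH) to the 2-aryl-1,3-dioxolane, driven by removal of methanol; the new acetal centre forms as a mixture and is destroyed in step 10.

**Step 10**
Reactants: 14 spiro acetal lactone (5S,6R; both C2 epimers)
Product: 17 cis-fused bicyclic ring B lactone (7R,8S,7'S,8'R) carrying free C8–OH and ring A closed, via silyl ketene acetal 15 (not isolated), via trimethylsilyl ether 16 (not isolated)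
Conditions: Me3SiOTf (1.2 equiv), Et3N (1.6 equiv), CH2Cl2, 0 °C to rt; then Me3SiOTf (0.8 equiv), −78 to −40 °C; then 1 M HCl, THF, 0 °C
Reagents that add atoms: none
Why: Proposed new method: Me3SiOTf with excess Et3N should first convert the lactone into silyl ketene acetal 15 while the amine-buffered acetal stays closed; the extra Me3SiOTf at −78 °C then silylates the acetal oxygen on C8, the C7'–O(C8) bond breaks to leave an aryl-stabilised oxocarbenium ion on the C9 oxygen, and C8' of the ketene acetal adds to C7' (intramolecular Mukaiyama-type addition), so that the dioxolane gives up one ring oxygen for C8' and the silyl group passes from the lactone oxygen to the C8 oxygen with turnover of Me3SiOTf. The closest known reactions are the Petasis–Ferrier rearrangement of 4-methylene-1,3-dioxolanes to tetrahydrofuranones, Lewis acid-promoted O-to-C rearrangements of acetals that carry an enol silane, and Me3SiOTf/amine enol silane formation followed by Mukaiyama addition to acetals. Ring A closes in a 5-(enolexo)-endo-trig mode, which an oxocarbenium acceptor tolerates as in the Petasis–Ferrier case. C8' is set by the tether: the C9–O=C7' arm hangs from C8 on the face of ring B opposite the C8 oxygen, so only the cis-fused bicycle with 8'-H cis to the C8 oxygen can form, and both acetal epimers of 14 converge on the same ion. C7' is set in the ring-closing transition state, where the (E)-oxocarbenium ion turns its aryl group to the convex face, away from ring B, to give the exo (7'S) aryl group. The step needs ionisation at the C8 oxygen (the ion on the C8 oxygen can only revert or lose the aldehyde by β-elimination) and an untouched C7–O lactone bond: reversible ionisation at −78 °C with capture of the less hindered primary oxocarbenium ion by the adjacent ketene acetal is relied on for the first, and the electron-poor 4-tosyloxy-3,5-dimethoxyphenyl group secures the second.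

**Step 11**
Reactants: 17 bicyclic ring B lactone (7R,8S,7'S,8'R)
Product: 18 the corresponding C9' lactol (both anomers)
Conditions: i-Bu2AlH (2.3 equiv), CH2Cl2, −78 °C; aq. potassium sodium tartrate
Reagents that add atoms: none
Why: Partial reduction of the lactone to the lactol; the aluminium lactolate is stable at −78 °C, the first equivalent of hydride is consumed by the C8 hydroxyl, and sulfonate and silyl ether are inert.

**Step 12**
Reactants: 18 C9' lactol
Product: 19 4'-O-(tert-butyldimethylsilyl)-4-O-tosylfraxiresinol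
Conditions: Et3SiH (4 equiv), BF3·OEt2 (2 equiv), CH2Cl2, −78 to −40 °C
Reagents that add atoms: none
Why: Ionic hydrogenation of the lactol through the ring B oxocarbenium ion turns C9' into CH2 without touching a stereocentre, since the lactol should ionise far more readily at low temperature than the benzylic ethers.

**Step 13**
Reactants: 19 4'-O-(tert-butyldimethylsilyl)-4-O-tosylfraxiresinol
Product: 21 fraxiresinol, via monotosylate 20 (not isolated)
Conditions: KOH, 1,4-dioxane/H2O, rt then 80 °C, under argon; aq. NH4Cl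
Reagents that add atoms: none
Why: Hydroxide cleaves the aryl silyl ether at room temperature and then the aryl sulfonate by attack at sulfur on heating (S–O cleavage), so no bond at a stereocentre is involved.

**Compound list**
1 | syringaldehyde (4-hydroxy-3,5-dimethoxybenzaldehyde) | COc1cc(C=O)cc(OC)c1O | starting material
2 | 4-formyl-2,6-dimethoxyphenyl 4-methylbenzenesulfonate | COc1cc(C=O)cc(OC)c1OS(=O)(=O)c2ccc(C)cc2 | intermediate
3 | triethyl phosphonoacetate | CCOC(=O)CP(=O)(OCC)OCC | starting material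
4 | tert-butyl bromoacetate | CC(C)(C)OC(=O)CBr | starting material
5 | 4-tert-butyl 1-ethyl 2-(diethoxyphosphoryl)butanedioate | CCOC(=O)C(CC(=O)OC(C)(C)C)P(=O)(OCC)OCC | intermediate
6 | 4-tert-butyl 1-ethyl (2E)-2-{[3,5-dimethoxy-4-(tosyloxy)phenyl]methylidene}butanedioate | CCOC(=O)/C(CC(=O)OC(C)(C)C)=C/c1cc(OC)c(OS(=O)(=O)c2ccc(C)cc2)c(OC)c1 | intermediate
7 | tert-butyl (3E)-4-[3,5-dimethoxy-4-(tosyloxy)phenyl]-3-formylbut-3-enoate (enal, not isolated) | O=C/C(CC(=O)OC(C)(C)C)=C/c1cc(OC)c(OS(=O)(=O)c2ccc(C)cc2)c(OC)c1 | intermediate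
8 | tert-butyl (3E)-4-[3,5-dimethoxy-4-(tosyloxy)phenyl]-3-(hydroxymethyl)but-3-enoate | OC/C(CC(=O)OC(C)(C)C)=C/c1cc(OC)c(OS(=O)(=O)c2ccc(C)cc2)c(OC)c1 | intermediate
9 | tert-butyl 2-{(2S,3S)-3-[3,5-dimethoxy-4-(tosyloxy)phenyl]-2-(hydroxymethyl)oxiran-2-yl}acetate | CC(C)(C)OC(=O)C[C@@]1(CO)O[C@H]1c1cc(OC)c(OS(=O)(=O)c2ccc(C)cc2)c(OC)c1 | intermediate
10 | (4S,5R)-5-[3,5-dimethoxy-4-(tosyloxy)phenyl]-4-hydroxy-4-(hydroxymethyl)oxolan-2-one | O=C1C[C@](O)(CO)[C@@H](c2cc(OC)c(OS(=O)(=O)c3ccc(C)cc3)c(OC)c2)O1 | intermediate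
11 | vanillin | COc1cc(C=O)ccc1O | starting material
12 | 4-[(tert-butyldimethylsilyl)oxy]-3-methoxybenzaldehyde | COc1cc(C=O)ccc1O[Si](C)(C)C(C)(C)C | intermediate
13 | tert-butyl[4-(dimethoxymethyl)-2-methoxyphenoxy]dimethylsilane | COC(OC)c1ccc(O[Si](C)(C)C(C)(C)C)c(OC)c1 | intermediate
14 | (5S,6R)-2-{4-[(tert-butyldimethylsilyl)oxy]-3-methoxyphenyl}-6-[3,5-dimethoxy-4-(tosyloxy)phenyl]-1,3,7-trioxaspiro[4.4]nonan-8-one, both C2 (C7') epimers, acetal centre left undefined | O=C1C[C@]2(COC(c3ccc(O[Si](C)(C)C(C)(C)C)c(OC)c3)O2)[C@@H](c2cc(OC)c(OS(=O)(=O)c3ccc(C)cc3)c(OC)c2)O1 | intermediate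
15 | (5S,6R)-8-[(trimethylsilyl)oxy]-1,3,7-trioxaspiro[4.4]non-8-ene analogue of 14 (lactone silyl ketene acetal, not isolated) | C[Si](C)(C)OC1=C[C@]2(COC(c3ccc(O[Si](C)(C)C(C)(C)C)c(OC)c3)O2)[C@@H](c2cc(OC)c(OS(=O)(=O)c3ccc(C)cc3)c(OC)c2)O1 | intermediate
16 | C8–O-trimethylsilyl ether of 17 (not isolated) | COc1cc([C@H]2OC[C@]3(O[Si](C)(C)C)[C@@H](c4cc(OC)c(OS(=O)(=O)c5ccc(C)cc5)c(OC)c4)OC(=O)[C@H]23)ccc1O[Si](C)(C)C(C)(C)C | intermediate
17 | (7R,8S,7'S,8'R) bicyclic lactone: ring B lactone O–C7–C8–C8'–C9'(=O) cis-fused at C8–C8' to ring A O–C7'–C8'–C8–C9; OH on C8; 3,5-dimethoxy-4-tosyloxyphenyl on C7 and 4-(tert-butyldimethylsilyloxy)-3-methoxyphenyl on C7', both exo (cis to 8-OH and 8'-H) | COc1cc([C@H]2OC[C@]3(O)[C@@H](c4cc(OC)c(OS(=O)(=O)c5ccc(C)cc5)c(OC)c4)OC(=O)[C@H]23)ccc1O[Si](C)(C)C(C)(C)C | intermediate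
18 | C9' lactol of 17 (both anomers, anomeric centre left undefined) | COc1cc([C@H]2OC[C@]3(O)[C@@H](c4cc(OC)c(OS(=O)(=O)c5ccc(C)cc5)c(OC)c4)OC(O)[C@H]23)ccc1O[Si](C)(C)C(C)(C)C | intermediate
19 | 4'-O-(tert-butyldimethylsilyl)-4-O-tosylfraxiresinol | COc1cc([C@H]2OC[C@]3(O)[C@@H](c4cc(OC)c(OS(=O)(=O)c5ccc(C)cc5)c(OC)c4)OC[C@H]23)ccc1O[Si](C)(C)C(C)(C)C | intermediate
20 | 4-O-tosylfraxiresinol (guaiacyl phenol free, not isolated) | COc1cc([C@H]2OC[C@]3(O)[C@@H](c4cc(OC)c(OS(=O)(=O)c5ccc(C)cc5)c(OC)c4)OC[C@H]23)ccc1O | intermediate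
21 | fraxiresinol, (7R,8S,7'S,8'R)-4,4'-dihydroxy-3,5,3'-trimethoxy-7,9':7',9-diepoxylignan-8-ol | COc1cc([C@H]2OC[C@]3(O)[C@@H](c4cc(OC)c(O)c(OC)c4)OC[C@H]23)ccc1O | target

**Step count**
Total: 13 steps. Longest linear sequence: 10 steps (1, 3, 4, 5, 6, 9, 10, 11, 12, 13).

**Steps most likely to fail**

1. Step 10. The acetal may open at the less hindered C9 oxygen, after which the ketene acetal can expel the C8 oxygen (β-elimination to a butenolide with loss of the aldehyde). Enol silane formation may also be slow, or the aryl group may turn endo in the ring closure. Fallback in known chemistry, setting out from 10 and returning at 17: 2,2-dimethoxypropane with pyridinium p-toluenesulfonate would give the spiro acetonide F1. Its lithium enolate (LiN(i-Pr)2, THF, −78 °C) should add to aldehyde 12 on the face opposite the C7 aryl group and the C8 oxygen to give the aldol adduct F2. Camphorsulfonic acid in methanol would then free the triol F3. BF3·OEt2 (cat.) in CH2Cl2 at −40 °C should close ring A by attack of the C9 hydroxyl on the C7' benzylic cation, the aryl group settling exo, to give 17.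

2. Step 6. Ionisation may occur at the fully substituted C8 with a 1,2-shift (Meinwald-type rearrangement), or inversion at C7 may be partly lost if a free benzylic cation intervenes. Fallback setting out from 9 and returning at 14: Ti(Oi-Pr)4-mediated opening with benzoic acid (chelate-directed SN2 at C7, inversion) would give the C7 benzoate F4. Acetalisation of its C8/C9 diol with 13 (pyridinium p-toluenesulfonate) would give the benzoate acetal F5. i-Bu2AlH at −78 °C would remove the benzoate to give the C7 alcohol F6. Catalytic NaH in THF would then close the lactone on the C7 alkoxide with loss of tert-butoxide and deliver 14 directly.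

3. Step 12. BF3 may ionise the C7'–O bond of the p-silyloxybenzyl ether, which would lead to reductive opening of ring A or epimerisation at C7'. Fallback setting out from 17 and returning at 19: LiBH4 in THF would reduce the lactone to the triol F7. TsCl in pyridine at 0 °C should sulfonylate only the primary C9' hydroxyl to give the monotosylate F8. NaH in THF would close ring B by 5-exo-tet attack of the C7 alkoxide on C9', which breaks no bond at a stereocentre, and give 19.

Further compounds
F1 | step 10 | (5S,6R)-6-[3,5-dimethoxy-4-(tosyloxy)phenyl]-2,2-dimethyl-1,3,7-trioxaspiro[4.4]nonan-8-one | O=C1C[C@]2(COC(C)(C)O2)[C@@H](c2cc(OC)c(OS(=O)(=O)c3ccc(C)cc3)c(OC)c2)O1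
F2 | step 10 | aldol adduct of F1 carrying on lignan C8' (face of the C9 methylene) the [4-(tert-butyldimethylsilyloxy)-3-methoxyphenyl](hydroxy)methyl group, carbinol epimers | O=C1[C@H](C(O)c3ccc(O[Si](C)(C)C(C)(C)C)c(OC)c3)[C@]2(COC(C)(C)O2)[C@@H](c2cc(OC)c(OS(=O)(=O)c3ccc(C)cc3)c(OC)c2)O1
F3 | step 10 | triol lactone from F2 after loss of the acetonide (C8–OH, C9–OH, C7'–OH) | O=C1[C@H](C(O)c3ccc(O[Si](C)(C)C(C)(C)C)c(OC)c3)[C@](O)(CO)[C@@H](c2cc(OC)c(OS(=O)(=O)c3ccc(C)cc3)c(OC)c2)O1
F4 | step 6 | tert-butyl (3S,4R)-4-(benzoyloxy)-4-[3,5-dimethoxy-4-(tosyloxy)phenyl]-3-hydroxy-3-(hydroxymethyl)butanoate | CC(C)(C)OC(=O)C[C@](O)(CO)[C@H](OC(=O)c1ccccc1)c1cc(OC)c(OS(=O)(=O)c2ccc(C)cc2)c(OC)c1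
F5 | step 6 | 2-aryl-1,3-dioxolane of the C8/C9 diol of F4 with the aryl group of 13 (acetal epimers) | CC(C)(C)OC(=O)C[C@]1(COC(c2ccc(O[Si](C)(C)C(C)(C)C)c(OC)c2)O1)[C@H](OC(=O)c1ccccc1)c1cc(OC)c(OS(=O)(=O)c2ccc(C)cc2)c(OC)c1
F6 | step 6 | C7 alcohol from F5 after removal of the benzoate | CC(C)(C)OC(=O)C[C@]1(COC(c2ccc(O[Si](C)(C)C(C)(C)C)c(OC)c2)O1)[C@H](O)c1cc(OC)c(OS(=O)(=O)c2ccc(C)cc2)c(OC)c1
F7 | step 12 | triol from reduction of lactone 17 (C7–OH, C8–OH, C9'–OH; ring A intact) | COc1cc([C@H]2OC[C@](O)([C@H](O)c3cc(OC)c(OS(=O)(=O)c4ccc(C)cc4)c(OC)c3)[C@@H]2CO)ccc1O[Si](C)(C)C(C)(C)C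
F8 | step 12 | C9' mono-p-toluenesulfonate of F7 | COc1cc([C@H]2OC[C@](O)([C@H](O)c3cc(OC)c(OS(=O)(=O)c4ccc(C)cc4)c(OC)c3)[C@@H]2COS(=O)(=O)c2ccc(C)cc2)ccc1O[Si](C)(C)C(C)(C)C
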